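**Plan**

1. Retrosynthesis: the secondary carbinol comes from a ketone (exo hydride). The bond between the CH2 of the one-carbon bridge and the bridgehead CH next to that ketone is then cut (intramolecular enolate alkylation), leaving a trans-anti-trans perhydrophenanthrene with an angular CH2X.
2. Rings B and C are cut together by an intramolecular Diels–Alder reaction (2-silyloxydiene on ring A, tethered (E)-enoate). Ring A is cut by a bromonium-initiated cyclisation/lactonisation of an acyclic triene diester.
3. Forward: chain assembly (carbonylation, allylic oxidation, Wittig, B-alkyl Suzuki) → ring A → rings B and C in one step → one-carbon bridge → reduction.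
4. Enabling feature: the quaternary B/C ring-fusion carbon carries an axial CH2 lying 1,4 across ring C from the α-CH of the ring-C ketone, and the Diels–Alder step leaves the enol ether on exactly that α-carbon. The enolate carbon therefore sits under CH2–OTf and closes the bicyclo[2.2.1]heptanone; O-alkylation would need a bridgehead enol ether.
5. Stereochemistry: Shi epoxidation → anti bromohydrin → bromonium relay (CHBr, quaternary C and ring-fusion CH of ring A); acid equilibration (tertiary carbinol); Diels–Alder chair/endo transition state and (E)-enoate (B/C fusion, quaternary C, isopropyl); tether (bridgehead CH); exo hydride (secondary carbinol).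

Key step: step 15

Remark on the chemistry: the target SMILES is read as having the ring-A tertiary hydroxyl axial (cis to the angular methyl, its methyl equatorial) and the secondary hydroxyl endo on the bicyclo[2.2.1]heptane; compounds 1, 6 and 7 are taken as commercial.

**Route**

Step 1
Reactants: 1 geranyl chloride
Product: 2 methyl (3E)-4,8-dimethylnona-3,7-dienoate
Conditions: CO (30 bar), MeOH, PdCl2(PPh3)2 (2 mol%), iPr2NEt, 50 °C
Reagents that add atoms: carbon monoxide [C-]#[O+]; methanol CO
Why: Palladium-catalysed alkoxycarbonylation of an allylic chloride (Tsuji type) through a π-allyl complex should insert CO at the unsubstituted terminus, keeping the (E)-trisubstituted alkene and adding the carboxyl carbon as a β,γ-unsaturated ester.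

Step 2
Reactants: 2 methyl (3E)-4,8-dimethylnona-3,7-dienoate
Product: 4 methyl (3E,7E)-4,8-dimethyl-9-oxonona-3,7-dienoate, via allylic alcohol 3 (not isolated)
Conditions: SeO2 (10 mol%), t-BuOOH, salicylic acid (cat.), CH2Cl2, rt; then MnO2, CH2Cl2, rt
Reagents that add atoms: tert-butyl hydroperoxide CC(C)(C)OO
Why: Sharpless SeO2/t-BuOOH allylic oxidation (ene reaction, then [2,3]-shift) should attack the (E)-methyl of the electron-rich terminal isopropylidene unit, and MnO2 should bring the allylic alcohol to the single (E)-enal.

Step 3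
Reactants: 4 methyl (3E,7E)-4,8-dimethyl-9-oxonona-3,7-dienoate
Product: 5 methyl (3E,7E)-4,8-dimethyldeca-3,7,9-trienoate
Conditions: Ph3PCH3Br, KN(SiMe3)2, THF, −78 → 0 °C
Reagents that add atoms: methyltriphenylphosphonium bromide C[P+](c1ccccc1)(c1ccccc1)c1ccccc1.[Br-]
Why: Wittig methylenation of the aldehyde at −78 °C should outrun deprotonation of the ester and give the terminal (E)-3-methyl-1,3-diene without change of alkene geometry.

Step 4
Reactants: 6 2-methylpropanal; 7 methyl (triphenylphosphoranylidene)acetate
Product: 9 methyl (2Z)-2-iodo-4-methylpent-2-enoate, via iodo ylide 8 (not isolated)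
Conditions: NIS, CH2Cl2, −20 °C; then 6, −20 °C → rt
Reagents that add atoms: N-iodosuccinimide O=C1CCC(=O)N1I
Why: Iodination of the stabilised ylide followed by Wittig olefination should place the ester trans to the isopropyl-bearing carbon, as usual for stabilised ylides, so that iodine is cis to isopropyl (Z).

Step 5
Reactants: 5 methyl (3E,7E)-4,8-dimethyldeca-3,7,9-trienoate; 9 methyl (2Z)-2-iodo-4-methylpent-2-enoate
Product: 11 triene diester, via B-alkyl-9-BBN 10 (not isolated)
Conditions: 9-BBN, THF, 0 °C → rt; then 9, PdCl2(dppf) (5 mol%), AsPh3 (5 mol%), Cs2CO3, DMF/H2O, rt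
Reagents that add atoms: none
Why: 9-BBN should hydroborate only the monosubstituted terminus of the diene (boron on the end carbon), and the B-alkyl Suzuki–Miyaura coupling should join this sp3 carbon to the iodoalkene with retention, giving the (E)-2-alkyl enoate that becomes the dienophile.

Step 6
Reactants: 11 triene diester
Product: 12 (7R,8R)-epoxy diester
Conditions: D-fructose-derived Shi ketone (30 mol%), Oxone (KHSO5), K2CO3, Bu4NHSO4 (cat.), MeCN/(MeO)2CH2/aq. Na2B4O7 buffer (pH 10.5), 0 °C
Reagents that add atoms: potassium peroxymonosulfate [K+].[O-]S(=O)(=O)OO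
Why: Shi asymmetric epoxidation (dioxirane, spiro transition state) should select the most electron-rich trisubstituted alkene, since the 3,4-alkene is deactivated by its CH2CO2Me group and the enoate is inert, and should give the (7R,8R)-epoxide that is the source of all absolute configuration.

Step 7
Reactants: 12 (7R,8R)-epoxy diester
Product: 13 (7S,8R)-bromohydrin diester
Conditions: Li2NiBr4, THF, 0 °C → rt; aq. work-up
Reagents that add atoms: dilithium tetrabromonickelate [Li+].[Li+].[Ni+2].[Br-].[Br-].[Br-].[Br-]
Why: SN2 opening of the trisubstituted epoxide by bromide at the less hindered secondary carbon (inversion) should give the anti bromohydrin with bromine on the secondary and hydroxyl on the tertiary carbon.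

Step 8
Reactants: 13 (7S,8R)-bromohydrin diester
Product: 16 cis-fused bromolactone, via tertiary mesylate 14 (not isolated), via trans-lactone 15 (not isolated)
Conditions: MsCl, Et3N, CH2Cl2, −40 °C; then (CF3)2CHOH (0.01 M), −40 → 0 °C; then MsOH, 40 °C
Reagents that add atoms: none
Why: Ionisation of the tertiary sulfonate with anchimeric assistance of the anti bromine (enantiospecific bromonium-initiated polyene cyclisation) should give a configurationally defined bromonium ion that the 3,4-alkene opens at the tertiary carbon through a chair transition state (bromine equatorial, new ring bond anti to it); the resulting tertiary cation is trapped by the ester carbonyl as the trans-lactone, which MsOH should equilibrate through that cation to the less strained cis-lactone (axial C–O, equatorial methyl).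

Step 9
Reactants: 16 cis-fused bromolactone
Product: 17 hydroxy Weinreb amide
Conditions: MeNH(OMe)·HCl, iPrMgCl, THF, −20 → 0 °C
Reagents that add atoms: N,O-dimethylhydroxylamine hydrochloride CNOC.Cl
Why: Weinreb aminolysis of the γ-lactone by the chloromagnesium amide (acyl–oxygen cleavage, so the tertiary carbinol centre is untouched) should be faster than attack on the α-branched conjugated ester.

Step 10
Reactants: 17 hydroxy Weinreb amide
Product: 18 triethylsilyl ether of the Weinreb amide
Conditions: Et3SiOTf, 2,6-lutidine, CH2Cl2, 0 °C → rt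
Reagents that add atoms: triethylsilyl trifluoromethanesulfonate CC[Si](CC)(CC)OS(=O)(=O)C(F)(F)F
Why: Silyl triflate/lutidine silylation of the hindered tertiary alcohol should stop relactonisation and later hemiketal formation.

Step 11
Reactants: 18 triethylsilyl ether of the Weinreb amide
Product: 19 vinyl ketone
Conditions: CH2=CHMgBr, THF, −78 → 0 °C; inverse quench into cold aq. NaHSO4
Reagents that add atoms: vinylmagnesium bromide C=C[Mg]Br
Why: Weinreb ketone synthesis, in which the chelated tetrahedral adduct prevents a second addition and the hindered conjugated ester should not react at low temperature.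

Step 12
Reactants: 19 vinyl ketone
Product: 20 (Z)-2-silyloxydiene
Conditions: t-BuMe2SiOTf, Et3N, CH2Cl2, −78 → 0 °C
Reagents that add atoms: tert-butyldimethylsilyl trifluoromethanesulfonate CC(C)(C)[Si](C)(C)OS(=O)(=O)C(F)(F)F
Why: Soft enolisation at the only α-CH2 of the vinyl ketone should give the 2-silyloxy-1,3-diene with the (Z)-enol ether geometry usual for this method, which places ring A on the outside of the diene terminus.

Step 13
Reactants: 20 (Z)-2-silyloxydiene
Product: 21 tricyclic silyl enol ether (rings A, B, C)
Conditions: toluene (0.005 M), BHT, Et3N (trace), 170 °C, sealed tube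
Reagents that add atoms: none
Why: Intramolecular Diels–Alder reaction of a 1,7,9-decatriene-type substrate, in which a chair-like tether with the allylic ring-A hydrogen eclipsing the enol ether (A1,3 strain) should set the anti relationship of the adjacent ring-fusion hydrogens, the endo-ester/exo-tether arrangement the trans B/C fusion and the quaternary carbon, and the (E)-enoate the isopropyl trans to the angular ester, while the new double bond is the enol ether needed for the next C–C bond.

Step 14
Reactants: 21 tricyclic silyl enol ether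
Product: 22 angular neopentyl alcohol
Conditions: iBu2AlH, CH2Cl2, −78 → 0 °C; aq. work-up
Reagents that add atoms: none
Why: iBu2AlH should reduce the hindered angular ester to the primary alcohol while the silyl enol ether, the silyl ether and the equatorial secondary bromide are inert.

Step 15
Reactants: 22 angular neopentyl alcohol
Product: 24 tetracyclic ketone, via neopentyl triflate 23 (not isolated)
Conditions: Tf2O, 2,6-di-tert-butyl-4-methylpyridine, CH2Cl2, −78 °C; then Bu4N(Ph3SiF2), THF, −78 → 0 °C
Reagents that add atoms: none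
Why: Fluoride cleaves the O–Si bond of the enol ether and releases, regiospecifically, the tetrabutylammonium enolate, whose α-carbon should displace the axial neopentyl triflate in an intramolecular SN2 reaction. The closest known reaction types are the cyclisation of cyclohexanone enolates bearing a 3-(sulfonyloxymethyl) group to bicyclo[2.2.1]heptan-2-ones (keto tosylate closures of camphor-type sesquiterpene syntheses) and the fluoride-mediated alkylation of silyl enol ethers. One five-membered ring is closed in the (enolexo)-5-exo-tet mode through the CH–CH2 side, which turns ring C into a boat and creates the one-carbon bridge. The only new stereocentre, the bridgehead CH, is dictated by the tether: the CH2 is held axial on the face anti to the ring-fusion hydrogen by the quaternary carbon set in step 13 and can bond only to that face. The step needs C- over O-alkylation and the enolate on the correct α-carbon; O-alkylation would give a bridgehead enol ether, the Diels–Alder-derived enol ether fixes the enolate position, and the equatorial secondary bromide has no anti-periplanar hydrogen for elimination and is neopentyl-shielded against substitution.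

Step 16
Reactants: 24 tetracyclic ketone
Product: 26 target bromo diol, via TES-protected diol 25 (not isolated)
Conditions: NaBH4, MeOH/THF, 0 °C; then 1 M HCl (aq), rt
Reagents that add atoms: none
Why: Hydride should add to the bicyclo[2.2.1]heptan-2-one from the exo face (syn to the one-carbon bridge, the endo face being screened by the endo hydrogens across the ring), giving the endo alcohol, which is also the less congested epimer next to the ring-A methyl; dilute acid then cleaves the tertiary triethylsilyl ether.

**Compound list**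

1 | geranyl chloride, (2E)-1-chloro-3,7-dimethylocta-2,6-diene | ClC/C=C(\C)CCC=C(C)C | starting material
2 | methyl (3E)-4,8-dimethylnona-3,7-dienoate | COC(=O)C/C=C(\C)CCC=C(C)C | intermediate
3 | methyl (3E,7E)-9-hydroxy-4,8-dimethylnona-3,7-dienoate | COC(=O)C/C=C(\C)CC/C=C(\C)CO | intermediate
4 | methyl (3E,7E)-4,8-dimethyl-9-oxonona-3,7-dienoate | COC(=O)C/C=C(\C)CC/C=C(\C)C=O | intermediate
5 | methyl (3E,7E)-4,8-dimethyldeca-3,7,9-trienoate | COC(=O)C/C=C(\C)CC/C=C(\C)C=C | intermediate
6 | 2-methylpropanal | CC(C)C=O | starting material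
7 | methyl (triphenylphosphoranylidene)acetate | COC(=O)C=P(c1ccccc1)(c1ccccc1)c1ccccc1 | starting material
8 | methyl iodo(triphenylphosphoranylidene)acetate | COC(=O)C(I)=P(c1ccccc1)(c1ccccc1)c1ccccc1 | intermediate
9 | methyl (2Z)-2-iodo-4-methylpent-2-enoate | CC(C)/C=C(\I)C(=O)OC | intermediate
10 | methyl (3E,7E)-10-(9-borabicyclo[3.3.1]nonan-9-yl)-4,8-dimethyldeca-3,7-dienoate | COC(=O)C/C=C(\C)CC/C=C(\C)CCB1C2CCCC1CCC2 | intermediate
11 | dimethyl (3E,7E)-4,8-dimethyl-11-[(E)-2-methylpropylidene]dodeca-3,7-dienedioate | COC(=O)C/C=C(\C)CC/C=C(\C)CC/C(C(=O)OC)=C\C(C)C | intermediate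
12 | dimethyl (3E,7R,8R)-7,8-epoxy-4,8-dimethyl-11-[(E)-2-methylpropylidene]dodec-3-enedioate | COC(=O)C/C=C(\C)CC[C@H]1O[C@]1(C)CC/C(C(=O)OC)=C\C(C)C | intermediate
13 | dimethyl (3E,7S,8R)-7-bromo-8-hydroxy-4,8-dimethyl-11-[(E)-2-methylpropylidene]dodec-3-enedioate | COC(=O)C/C=C(\C)CC[C@H](Br)[C@](C)(O)CC/C(C(=O)OC)=C\C(C)C | intermediate
14 | dimethyl (3E,7S,8R)-7-bromo-8-(methanesulfonyloxy)-4,8-dimethyl-11-[(E)-2-methylpropylidene]dodec-3-enedioate | COC(=O)C/C=C(\C)CC[C@H](Br)[C@](C)(OS(C)(=O)=O)CC/C(C(=O)OC)=C\C(C)C | intermediate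
15 | methyl (2E)-2-{2-[(3aS,4S,5S,7aS)-5-bromo-4,7a-dimethyl-2-oxooctahydro-1-benzofuran-4-yl]ethyl}-4-methylpent-2-enoate (trans-fused lactone) | CC(C)/C=C(C(=O)OC)\CC[C@]1(C)[C@@H](Br)CC[C@]2(C)OC(=O)C[C@@H]12 | intermediate
16 | methyl (2E)-2-{2-[(3aS,4S,5S,7aR)-5-bromo-4,7a-dimethyl-2-oxooctahydro-1-benzofuran-4-yl]ethyl}-4-methylpent-2-enoate (cis-fused lactone) | CC(C)/C=C(C(=O)OC)\CC[C@]1(C)[C@@H](Br)CC[C@@]2(C)OC(=O)C[C@@H]12 | intermediate
17 | methyl (2E)-2-{2-[(1S,2S,3R,6S)-6-bromo-3-hydroxy-2-{2-[methoxy(methyl)amino]-2-oxoethyl}-1,3-dimethylcyclohexyl]ethyl}-4-methylpent-2-enoate | CC(C)/C=C(C(=O)OC)\CC[C@]1(C)[C@@H](Br)CC[C@@](C)(O)[C@H]1CC(=O)N(C)OC | intermediate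
18 | methyl (2E)-2-{2-[(1S,2S,3R,6S)-6-bromo-2-{2-[methoxy(methyl)amino]-2-oxoethyl}-1,3-dimethyl-3-(triethylsilyloxy)cyclohexyl]ethyl}-4-methylpent-2-enoate | CC(C)/C=C(C(=O)OC)\CC[C@]1(C)[C@@H](Br)CC[C@@](C)(O[Si](CC)(CC)CC)[C@H]1CC(=O)N(C)OC | intermediate
19 | methyl (2E)-2-{2-[(1S,2S,3R,6S)-6-bromo-1,3-dimethyl-2-(2-oxobut-3-en-1-yl)-3-(triethylsilyloxy)cyclohexyl]ethyl}-4-methylpent-2-enoate | CC(C)/C=C(C(=O)OC)\CC[C@]1(C)[C@@H](Br)CC[C@@](C)(O[Si](CC)(CC)CC)[C@H]1CC(=O)C=C | intermediate
20 | methyl (2E)-2-{2-[(1S,2S,3R,6S)-6-bromo-2-[(1Z)-2-(tert-butyldimethylsilyloxy)buta-1,3-dien-1-yl]-1,3-dimethyl-3-(triethylsilyloxy)cyclohexyl]ethyl}-4-methylpent-2-enoate | CC(C)/C=C(C(=O)OC)\CC[C@]1(C)[C@@H](Br)CC[C@@](C)(O[Si](CC)(CC)CC)[C@H]1/C=C(\O[Si](C)(C)C(C)(C)C)C=C | intermediate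
21 | methyl 8-bromo-4-(tert-butyldimethylsilyloxy)-5,8a-dimethyl-1-(propan-2-yl)-5-(triethylsilyloxy)-1,2,4a,4b,5,6,7,8,8a,9,10,10a-dodecahydrophenanthrene-10a-carboxylate; trans-anti-trans (4a-H and 4b-H anti, 4b-H trans to 8a-CH3, 10a-CO2Me trans to 4a-H), isopropyl trans to the angular ester, Br equatorial and cis to 8a-CH3, 5-OSiEt3 cis to 8a-CH3 | CC(C)[C@@H]1CC=C(O[Si](C)(C)C(C)(C)C)[C@H]2[C@@H]3[C@](C)(O[Si](CC)(CC)CC)CC[C@H](Br)[C@@]3(C)CC[C@]12C(=O)OC | intermediate
22 | the 10a-hydroxymethyl compound corresponding to 21 (ester reduced to CH2OH, same configuration) | CC(C)[C@@H]1CC=C(O[Si](C)(C)C(C)(C)C)[C@H]2[C@@H]3[C@](C)(O[Si](CC)(CC)CC)CC[C@H](Br)[C@@]3(C)CC[C@]12CO | intermediate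
23 | trifluoromethanesulfonate of 22 (angular CH2OTf) | CC(C)[C@@H]1CC=C(O[Si](C)(C)C(C)(C)C)[C@H]2[C@@H]3[C@](C)(O[Si](CC)(CC)CC)CC[C@H](Br)[C@@]3(C)CC[C@]12COS(=O)(=O)C(F)(F)F | intermediate
24 | tetracyclic ketone: target skeleton with C=O in place of the secondary carbinol and OSiEt3 on the tertiary carbinol | CC(C)[C@@H]1C[C@H]2C[C@@]13CC[C@]1(C)[C@@H](Br)CC[C@@](C)(O[Si](CC)(CC)CC)[C@H]1[C@@H]3C2=O | intermediate
25 | tertiary O-triethylsilyl ether of the target (secondary hydroxyl endo) | CC(C)[C@@H]1C[C@H]2C[C@@]13CC[C@]1(C)[C@@H](Br)CC[C@@](C)(O[Si](CC)(CC)CC)[C@H]1[C@@H]3[C@H]2O | intermediate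
26 | target bromo diol CNP0295684.1 | CC(C)[C@@H]1C[C@H]2C[C@@]13CC[C@]1(C)[C@@H](Br)CC[C@@](C)(O)[C@H]1[C@@H]3[C@H]2O | target

**Count and risks**

Total step count: 16. Longest linear sequence: 15 steps (steps 1–3 and 5–16); step 4 is a one-step branch.

The three steps most likely to fail:

Step 13. The cycloaddition may be slow because the tether forces the diene and dienophile to pair against their natural polarisation and the dienophile is trisubstituted. Endo/exo control may erode at 170 °C, and the oxygen on the enol ether carbon is pushed toward the ring-A methyl as ring B forms. The fallback raises dienophile reactivity by changing its oxidation level: starting from 20, iBu2AlH (CH2Cl2, −78 °C) should reduce only the enoate to the allylic alcohol F1, and MnO2 should give the enal F2. The enal should cyclise at 80–110 °C with a stronger endo preference of the formyl group to the aldehyde cycloadduct F3, and NaBH4 then gives 22, where the route is rejoined.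

Step 15. The neopentyl triflate may ionise and rearrange before closure, the displacement at the neopentyl carbon may be too slow so that the enolate is simply protonated, or the tertiary silyl ether may be lost to fluoride. The fallback closes the same bond by a radical instead of an enolate. From 22, the triflate 23 is made as before and treated with Bu4NI to give the neopentyl iodide F4. (Me3Si)3SiH with Et3B/O2 should abstract iodine much faster than the secondary bromine, and the primary radical should add 5-exo to the silyl enol ether. The α-silyloxy radical takes hydrogen from the exo face, which gives the endo silyl ether directly as the bis-silyl ether F5. HF·pyridine then gives 26, where the route is rejoined.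

Step 8. Enantiopurity may erode by bromonium transfer between alkenes, the tertiary sulfonate may lose a proton instead of cyclising, or the lactone equilibration may stop short. The fallback generates the bromonium ion directly on the alkene: from 11, Et2SBr·SbCl5Br (MeNO2, −25 °C) should give the racemic trans-lactone, that is 15 together with the enantiomer of trans-lactone 15 F6. MsOH equilibration should give racemic cis-lactone, that is 16 together with the enantiomer of cis-lactone 16 F7, and preparative chromatography on a chiral stationary phase returns 16, where the route is rejoined.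

**Further compounds**

F1 | step 13 | (2E)-2-{2-[(1S,2S,3R,6S)-6-bromo-2-[(1Z)-2-(tert-butyldimethylsilyloxy)buta-1,3-dien-1-yl]-1,3-dimethyl-3-(triethylsilyloxy)cyclohexyl]ethyl}-4-methylpent-2-en-1-ol | CC(C)/C=C(CO)\CC[C@]1(C)[C@@H](Br)CC[C@@](C)(O[Si](CC)(CC)CC)[C@H]1/C=C(\O[Si](C)(C)C(C)(C)C)C=C
F2 | step 13 | (2E)-2-{2-[(1S,2S,3R,6S)-6-bromo-2-[(1Z)-2-(tert-butyldimethylsilyloxy)buta-1,3-dien-1-yl]-1,3-dimethyl-3-(triethylsilyloxy)cyclohexyl]ethyl}-4-methylpent-2-enal | CC(C)/C=C(C=O)\CC[C@]1(C)[C@@H](Br)CC[C@@](C)(O[Si](CC)(CC)CC)[C@H]1/C=C(\O[Si](C)(C)C(C)(C)C)C=C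
F3 | step 13 | 10a-carbaldehyde analogue of 21 (CHO in place of CO2Me, same configuration) | CC(C)[C@@H]1CC=C(O[Si](C)(C)C(C)(C)C)[C@H]2[C@@H]3[C@](C)(O[Si](CC)(CC)CC)CC[C@H](Br)[C@@]3(C)CC[C@]12C=O
F4 | step 15 | angular neopentyl iodide corresponding to 22 (CH2I in place of CH2OH) | CC(C)[C@@H]1CC=C(O[Si](C)(C)C(C)(C)C)[C@H]2[C@@H]3[C@](C)(O[Si](CC)(CC)CC)CC[C@H](Br)[C@@]3(C)CC[C@]12CI
F5 | step 15 | bis-silyl ether of the target (endo secondary OSi(t-Bu)Me2, tertiary OSiEt3) | CC(C)[C@@H]1C[C@H]2C[C@@]13CC[C@]1(C)[C@@H](Br)CC[C@@](C)(O[Si](CC)(CC)CC)[C@H]1[C@@H]3[C@H]2O[Si](C)(C)C(C)(C)C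
F6 | step 8 | enantiomer of trans-lactone 15, (3aR,4R,5R,7aR) | CC(C)/C=C(C(=O)OC)\CC[C@@]1(C)[C@H](Br)CC[C@@]2(C)OC(=O)C[C@H]12
F7 | step 8 | enantiomer of cis-lactone 16, (3aR,4R,5R,7aS) | CC(C)/C=C(C(=O)OC)\CC[C@@]1(C)[C@H](Br)CC[C@]2(C)OC(=O)C[C@H]12
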